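**Retrosynthetic overview**
- The target comes from one global hydrogenolysis of a protected trimer that carries 18 O-benzyl groups and two blocking bromines on the top A ring.
- The protected trimer is assembled in one flask: two catalyst-controlled oxa-[4+2] cycloadditions of o-quinone methides with one (Z)-enol gallate build the C rings of the top and middle epicatechin-gallate units with the gallates already in place, then a C4(top)→C8(middle) Friedel–Crafts union.
- The o-quinone methide precursors are an o-hydroxybenzhydrol (8-lithio-tetra-O-benzylcatechin plus 4,6-bis(benzyloxy)-2-hydroxybenzaldehyde) for the middle ring, and the 3,5-dibromo derivative of the same aldehyde plus HC(OMe)3 for the top ring.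
- The dienophile comes from Ru-catalysed Z-selective addition of tri-O-benzylgallic acid to 3,4-bis(benzyloxy)phenylacetylene.
- Ring order: the catechin C ring is taken from the chiral pool; the top C ring and then the middle C ring are formed in the key step.

Assumption: the SMILES is read as (−)-epicatechin-3-O-gallate-(4β→8)-(−)-epicatechin-3-O-gallate-(4β→8)-(+)-catechin (C2/C3 = 2R,3R; 2R,3R; 2R,3S; each interflavan bond trans to the neighbouring 3-O-galloyl). The catalyst is defined as the enantiomer that gives the (2R,3R) sense, which is checked by a test cycloaddition.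

**Step 1**
Reactants: 1 (+)-catechin
Product: 2 5,7,3',4'-tetra-O-benzyl-(+)-catechin
Conditions: BnBr (4.4 equiv), K2CO3 (5 equiv), DMF, 0 °C→rt, Ar
Reagents that add atoms: benzyl bromide, BrCc1ccccc1
Why: Williamson etherification; K2CO3 deprotonates only the four phenols, so the secondary 3-OH stays free and C2/C3 are untouched.

**Step 2**
Reactants: 2 5,7,3',4'-tetra-O-benzyl-(+)-catechin
Product: 3 8-bromo-5,7,3',4'-tetra-O-benzyl-(+)-catechin
Conditions: NBS (1.05 equiv), CH2Cl2, −40 °C→rt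
Reagents that add atoms: N-bromosuccinimide, O=C1CCC(=O)N1Br
Why: Electrophilic aromatic bromination; C8, flanked by O1 and the 7-OBn group, is the most nucleophilic A-ring position of 5,7-di-O-benzylflavans.

**Step 3**
Reactants: 4 2,4,6-trihydroxybenzaldehyde
Product: 5 4,6-bis(benzyloxy)-2-hydroxybenzaldehyde
Conditions: BnBr (2.05 equiv), K2CO3 (2.2 equiv), DMF, rt
Reagents that add atoms: benzyl bromide, BrCc1ccccc1
Why: Williamson etherification; the OH that is hydrogen-bonded to the aldehyde is the least nucleophilic, so alkylation stops after the 4- and 6-OH.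

**Step 4**
Reactants: 3 8-bromo-5,7,3',4'-tetra-O-benzyl-(+)-catechin; 5 4,6-bis(benzyloxy)-2-hydroxybenzaldehyde
Product: 8 o-hydroxybenzhydrol (both carbinol epimers), via 8-lithio lithium alkoxide 6 (not isolated), via lithium phenoxide 7 (not isolated)
Conditions: 3, n-BuLi (2.1 equiv), THF, −78 °C; separately 5, LiHMDS (1.0 equiv), THF, −78 °C; combine, −78→0 °C; H2O/pH 7 buffer; used crude
Reagents that add atoms: none
Why: Bromine–lithium exchange followed by 1,2-addition of the aryllithium to the aldehyde, whose phenol is masked as its lithium salt; the new carbinol centre is formed unselectively but becomes sp2 in step 8.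

**Step 5**
Reactants: 5 4,6-bis(benzyloxy)-2-hydroxybenzaldehyde
Product: 9 4,6-bis(benzyloxy)-3,5-dibromo-2-hydroxybenzaldehyde
Conditions: NBS (2.1 equiv), MeCN, 0 °C→rt, dark
Reagents that add atoms: N-bromosuccinimide, O=C1CCC(=O)N1Br
Why: Electrophilic aromatic bromination of both remaining ring positions gives a top-ring precursor with no nucleophilic C–H, so this unit can only act as an electrophile; the bromines leave in step 9.

**Step 6**
Reactants: 10 3,4-bis(benzyloxy)benzaldehyde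
Product: 11 1,2-bis(benzyloxy)-4-ethynylbenzene
Conditions: dimethyl (1-diazo-2-oxopropyl)phosphonate (1.3 equiv), K2CO3 (2 equiv), MeOH/THF, rt
Reagents that add atoms: dimethyl (1-diazo-2-oxopropyl)phosphonate, COP(=O)(OC)C(=[N+]=[N-])C(C)=O
Why: Ohira–Bestmann (Seyferth–Gilbert) homologation of an aryl aldehyde under mild base that leaves benzyl ethers intact.

**Step 7**
Reactants: 11 1,2-bis(benzyloxy)-4-ethynylbenzene; 12 3,4,5-tris(benzyloxy)benzoic acid
Product: 13 (Z)-2-[3,4-bis(benzyloxy)phenyl]ethenyl 3,4,5-tris(benzyloxy)benzoate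
Conditions: [Ru(η3-methallyl)2(dppb)] (2 mol%), PhMe, 50 °C; Et3N-deactivated silica
Reagents that add atoms: none
Why: Ruthenium-vinylidene anti-Markovnikov hydroacyloxylation of a terminal alkyne, which delivers the Z-enol ester; this alkene geometry later becomes the 2,3-cis relationship.

**Step 8**
Reactants: 9 4,6-bis(benzyloxy)-3,5-dibromo-2-hydroxybenzaldehyde (1.15 equiv); 13 (Z)-enol gallate (2.3 equiv); 8 o-hydroxybenzhydrol (1.0 equiv)
Product: 19 octadeca-O-benzyl-6,8-dibromo trimer (Br on the top A ring), via dimethyl acetal 14 (not isolated), via methoxy quinone methide 15 (not isolated), via 4-methoxyflavan gallate 16 (not isolated), via benzhydryl quinone methide 17 (not isolated), via protected dimer 18 (not isolated)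
Conditions: (i) 9, 13, HC(OMe)3 (1.3 equiv), 3,3'-bis(2,4,6-triisopropylphenyl)-BINOL N-triflylphosphoramide (10 mol%, whichever enantiomer delivers the 2R,3R cycloadducts), 4 Å MS, CH2Cl2, −20→0 °C; (ii) 8 added slowly, −20 °C; (iii) TMSOTf (0.5 equiv), −78 °C; Et3N
Reagents that add atoms: none
Why: Proposed new method: two chiral-Brønsted-acid-catalysed inverse-demand oxa-[4+2] cycloadditions of o-quinone methides with Z-enol gallate 13 in one flask — 9 is acetalised by HC(OMe)3 to 14 and loses MeOH to ion-paired 15, 8 loses water to 17, and in both the acyloxy-bearing alkene carbon (its partner carries the cation-stabilising 3,4-dibenzyloxyphenyl group) bonds to the methide carbon while the quinone methide oxygen closes on the benzylic carbon suprafacially, so Z becomes 2,3-cis and the catalyst-selected alkene face gives (2R,3R) in both C rings; for 17 the Z-dienophile is expected to add exo, with the galloyloxy group turned away from the cleft between the 5-OBn group and the twisted flavan-8-yl group, which puts the catechin unit trans to the 3-O-gallate (4β); TMSOTf then ionises C4–OMe of 16, the 3-O-galloyl carbonyl shields the α face, and C8 of the new ring of 18 (the most nucleophilic free C–H, the top unit being fully brominated) attacks from the β face to give the second 4β→8 bond; closest known reaction types are phosphoramide-catalysed [4+2] of o-hydroxybenzhydrol-derived quinone methides with styrenes, the salicylaldehyde/orthoformate/alkene synthesis of 4-alkoxychromans, and TMSOTf-mediated C4→C8 flavan coupling with 3-O-acyl participation.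

**Step 9**
Reactants: 19 octadeca-O-benzyl-6,8-dibromo trimer
Product: 20 epicatechin-3-O-gallate-(4β→8)-epicatechin-3-O-gallate-(4β→8)-catechin (target)
Conditions: H2 (1 atm), 20% Pd(OH)2/C, NaOAc (2.5 equiv), THF/MeOH/H2O, rt; Sephadex LH-20
Reagents that add atoms: none
Why: Hydrogenolysis over Pearlman's catalyst cleaves all 18 benzyl ethers and both aryl C–Br bonds, while NaOAc buffers the HBr so the acid-labile interflavan bonds, the gallate esters and all stereocentres survive.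

**Compound list**
1 | (+)-catechin, (2R,3S)-2-(3,4-dihydroxyphenyl)chromane-3,5,7-triol | O[C@H]1Cc2c(O)cc(O)cc2O[C@@H]1c1ccc(O)c(O)c1 | starting material
2 | 5,7,3',4'-tetra-O-benzyl-(+)-catechin (2R,3S) | O[C@H]1Cc2c(OCc3ccccc3)cc(OCc3ccccc3)cc2O[C@@H]1c1ccc(OCc2ccccc2)c(OCc2ccccc2)c1 | intermediate
3 | 8-bromo-5,7,3',4'-tetra-O-benzyl-(+)-catechin (2R,3S) | O[C@H]1Cc2c(OCc3ccccc3)cc(OCc3ccccc3)c(Br)c2O[C@@H]1c1ccc(OCc2ccccc2)c(OCc2ccccc2)c1 | intermediate
4 | 2,4,6-trihydroxybenzaldehyde | O=Cc1c(O)cc(O)cc1O | starting material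
5 | 4,6-bis(benzyloxy)-2-hydroxybenzaldehyde | O=Cc1c(O)cc(OCc2ccccc2)cc1OCc1ccccc1 | intermediate
6 | 8-lithio-5,7,3',4'-tetra-O-benzylcatechin lithium 3-alkoxide (2R,3S) | [Li]O[C@H]1Cc2c(OCc3ccccc3)cc(OCc3ccccc3)c([Li])c2O[C@@H]1c1ccc(OCc2ccccc2)c(OCc2ccccc2)c1 | intermediate
7 | lithium 3,5-bis(benzyloxy)-2-formylphenoxide | [Li]Oc1cc(OCc2ccccc2)cc(OCc2ccccc2)c1C=O | intermediate
8 | (2R,3S)-5,7-bis(benzyloxy)-2-[3,4-bis(benzyloxy)phenyl]-8-{[2,4-bis(benzyloxy)-6-hydroxyphenyl](hydroxy)methyl}chroman-3-ol, both carbinol epimers | O[C@H]1Cc2c(OCc3ccccc3)cc(OCc3ccccc3)c(C(O)c3c(O)cc(OCc4ccccc4)cc3OCc3ccccc3)c2O[C@@H]1c1ccc(OCc2ccccc2)c(OCc2ccccc2)c1 | intermediate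
9 | 4,6-bis(benzyloxy)-3,5-dibromo-2-hydroxybenzaldehyde | O=Cc1c(O)c(Br)c(OCc2ccccc2)c(Br)c1OCc1ccccc1 | intermediate
10 | 3,4-bis(benzyloxy)benzaldehyde | O=Cc1ccc(OCc2ccccc2)c(OCc2ccccc2)c1 | starting material
11 | 1,2-bis(benzyloxy)-4-ethynylbenzene | C#Cc1ccc(OCc2ccccc2)c(OCc2ccccc2)c1 | intermediate
12 | 3,4,5-tris(benzyloxy)benzoic acid | OC(=O)c1cc(OCc2ccccc2)c(OCc2ccccc2)c(OCc2ccccc2)c1 | starting material
13 | (Z)-2-[3,4-bis(benzyloxy)phenyl]ethenyl 3,4,5-tris(benzyloxy)benzoate | O=C(O/C=C\c1ccc(OCc2ccccc2)c(OCc2ccccc2)c1)c1cc(OCc2ccccc2)c(OCc2ccccc2)c(OCc2ccccc2)c1 | intermediate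
14 | 3,5-bis(benzyloxy)-2,4-dibromo-6-(dimethoxymethyl)phenol | COC(OC)c1c(O)c(Br)c(OCc2ccccc2)c(Br)c1OCc1ccccc1 | intermediate
15 | 3,5-bis(benzyloxy)-2,4-dibromo-6-(methoxymethylidene)cyclohexa-2,4-dien-1-one | COC=C1C(=O)C(Br)=C(OCc2ccccc2)C(Br)=C1OCc1ccccc1 | intermediate
16 | (2R,3R)-5,7-bis(benzyloxy)-2-[3,4-bis(benzyloxy)phenyl]-6,8-dibromo-4-methoxychroman-3-yl 3,4,5-tris(benzyloxy)benzoate, C4 epimers | COC1c2c(OCc3ccccc3)c(Br)c(OCc3ccccc3)c(Br)c2O[C@H](c2ccc(OCc3ccccc3)c(OCc3ccccc3)c2)[C@@H]1OC(=O)c1cc(OCc2ccccc2)c(OCc2ccccc2)c(OCc2ccccc2)c1 | intermediate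
17 | (2R,3S)-5,7-bis(benzyloxy)-2-[3,4-bis(benzyloxy)phenyl]-8-{[2,4-bis(benzyloxy)-6-oxocyclohexa-2,4-dien-1-ylidene]methyl}chroman-3-ol | O=C1C=C(OCc2ccccc2)C=C(OCc2ccccc2)C1=Cc1c(OCc2ccccc2)cc(OCc2ccccc2)c2c1O[C@H](c1ccc(OCc3ccccc3)c(OCc3ccccc3)c1)[C@@H](O)C2 | intermediate
18 | undeca-O-benzyl (2R,3R)-epicatechin-3-O-gallate-(4β→8)-(2R,3S)-catechin, catechin 3-OH free | O=C(O[C@@H]1[C@@H](c2c(OCc3ccccc3)cc(OCc3ccccc3)c3c2O[C@H](c2ccc(OCc4ccccc4)c(OCc4ccccc4)c2)[C@@H](O)C3)c2c(OCc3ccccc3)cc(OCc3ccccc3)cc2O[C@@H]1c1ccc(OCc2ccccc2)c(OCc2ccccc2)c1)c1cc(OCc2ccccc2)c(OCc2ccccc2)c(OCc2ccccc2)c1 | intermediate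
19 | octadeca-O-benzyl 6,8-dibromo-(2R,3R)-epicatechin-3-O-gallate-(4β→8)-(2R,3R)-epicatechin-3-O-gallate-(4β→8)-(2R,3S)-catechin, Br on the top unit, catechin 3-OH free | O=C(O[C@@H]1[C@@H](c2c(OCc3ccccc3)cc(OCc3ccccc3)c3c2O[C@H](c2ccc(OCc4ccccc4)c(OCc4ccccc4)c2)[C@@H](O)C3)c2c(OCc3ccccc3)cc(OCc3ccccc3)c([C@H]3c4c(OCc5ccccc5)c(Br)c(OCc5ccccc5)c(Br)c4O[C@H](c4ccc(OCc5ccccc5)c(OCc5ccccc5)c4)[C@@H]3OC(=O)c3cc(OCc4ccccc4)c(OCc4ccccc4)c(OCc4ccccc4)c3)c2O[C@@H]1c1ccc(OCc2ccccc2)c(OCc2ccccc2)c1)c1cc(OCc2ccccc2)c(OCc2ccccc2)c(OCc2ccccc2)c1 | intermediate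
20 | (−)-epicatechin-3-O-gallate-(4β→8)-(−)-epicatechin-3-O-gallate-(4β→8)-(+)-catechin, CNP0269915.2 | O=C(O[C@@H]1[C@@H](c2c(O)cc(O)c3c2O[C@H](c2ccc(O)c(O)c2)[C@@H](O)C3)c2c(O)cc(O)c([C@H]3c4c(O)cc(O)cc4O[C@H](c4ccc(O)c(O)c4)[C@@H]3OC(=O)c3cc(O)c(O)c(O)c3)c2O[C@@H]1c1ccc(O)c(O)c1)c1cc(O)c(O)c(O)c1 | target

**Totals**
Total step count: 9. Longest linear sequence: 5 (steps 1, 2, 4, 8, 9).

**Three steps most likely to fail**

Step 8. The weakest point is the cycloaddition of the crowded, strongly donor-stabilised quinone methide 17: it may be slow, may add endo (giving the 3,4-cis ring), or may leak to 2,3-trans through a stepwise path. The fallback sets out from 5 and comes back at 18, and builds the middle ring before the interflavan bond. Aldehyde 5 is cyclised with 13 and HC(OMe)3 under the same chiral acid to the unblocked 4-methoxyflavan gallate, (2R,3R)-5,7-bis(benzyloxy)-2-[3,4-bis(benzyloxy)phenyl]-4-methoxychroman-3-yl 3,4,5-tris(benzyloxy)benzoate F1. F1 is then coupled (TMSOTf, −78 °C) with a threefold excess of 2, which is recovered, so that the 3-O-galloyl group steers C8 of 2 to the β face. This gives 18, now isolated, which is joined to 16 (made alone from 9 and 13) as in stage (iii) to reach 19.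

Step 4. The hindered aryllithium 6 may add poorly to the deactivated phenoxide-aldehyde 7, and 8 ionises easily on handling. The fallback sets out from 5 and comes back at 8 without bromide or organolithium. Pinnick oxidation of 5 gives 2,4-bis(benzyloxy)-6-hydroxybenzoic acid F2. Its mixed anhydride with trifluoroacetic anhydride acylates C8 of 2 (Friedel–Crafts) to give the benzophenone [(2R,3S)-5,7-bis(benzyloxy)-2-[3,4-bis(benzyloxy)phenyl]-3-hydroxychroman-8-yl][2,4-bis(benzyloxy)-6-hydroxyphenyl]methanone F3. NaBH4 reduction of this o-hydroxy ketone gives 8.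

Step 7. The electron-rich alkyne and the bulky acid may give low Z-selectivity or Markovnikov adducts, and 13 is acid-sensitive. The fallback sets out from 10 and comes back at 13. Z-selective Wittig bromomethylenation of 10 (Ph3P=CHBr, KOtBu, THF, −78 °C) gives (Z)-1,2-bis(benzyloxy)-4-(2-bromoethenyl)benzene F4. Copper-catalysed C–O coupling of F4 with the caesium salt of 12 (CuI, diamine ligand, Cs2CO3, toluene) proceeds with retention of geometry to 13.

**Further compounds**
F1 | step 8 | (2R,3R)-5,7-bis(benzyloxy)-2-[3,4-bis(benzyloxy)phenyl]-4-methoxychroman-3-yl 3,4,5-tris(benzyloxy)benzoate, C4 epimers | COC1c2c(OCc3ccccc3)cc(OCc3ccccc3)cc2O[C@H](c2ccc(OCc3ccccc3)c(OCc3ccccc3)c2)[C@@H]1OC(=O)c1cc(OCc2ccccc2)c(OCc2ccccc2)c(OCc2ccccc2)c1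
F2 | step 4 | 2,4-bis(benzyloxy)-6-hydroxybenzoic acid | OC(=O)c1c(O)cc(OCc2ccccc2)cc1OCc1ccccc1
F3 | step 4 | [(2R,3S)-5,7-bis(benzyloxy)-2-[3,4-bis(benzyloxy)phenyl]-3-hydroxychroman-8-yl][2,4-bis(benzyloxy)-6-hydroxyphenyl]methanone | O[C@H]1Cc2c(OCc3ccccc3)cc(OCc3ccccc3)c(C(=O)c3c(O)cc(OCc4ccccc4)cc3OCc3ccccc3)c2O[C@@H]1c1ccc(OCc2ccccc2)c(OCc2ccccc2)c1
F4 | step 7 | (Z)-1,2-bis(benzyloxy)-4-(2-bromoethenyl)benzene | Br/C=C\c1ccc(OCc2ccccc2)c(OCc2ccccc2)c1
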